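**Retrosynthetic overview**
1. The pyran ring is closed last: the O1–C2 bond and the C3=C4 alkene come from an enantioselective 6-endo oxidative oxypalladation of a C-geranylated, dearomatised acyl trione, which sets the (2R) quaternary centre.
2. The geranyl trione comes from C-alkylation of the gem-dimethyl acyl trione with (E)-geranyl bromide at its one free ring CH.
3. The gem-dimethyl trione comes from dearomative double C-methylation of (R)-2-methylbutanoylphloroglucinol.
4. The acylphloroglucinol comes from Friedel–Crafts acylation of phloroglucinol with (R)-2-methylbutanoyl chloride; the side-chain centre is bought.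
5. Ring order: the carbocycle (bought as the arene, then dearomatised) first, the pyran ring last.

Assumption: (2R)-2-methylbutanoic acid (≥98% ee) and (E)-geranyl bromide are bought as such, and the ligand antipode written in step 5, (M,S,S), is taken to put palladium on the C3′-Si face (if a two-run screen shows the opposite sense, its mirror image (P,R,R) is used and nothing else changes).

**Route**

Step 1
Reactants: 1 (2R)-2-methylbutanoic acid
Product: 2 (2R)-2-methylbutanoyl chloride
Conditions: (COCl)2 (1.2 equiv), DMF (cat.), CH2Cl2, 0 °C → rt, 2 h; excess reagent evaporated, crude 2 used at once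
Reagents that add atoms: oxalyl chloride, ClC(=O)C(=O)Cl
Why: Acid chloride formation through the chloroiminium (Vilsmeier-type) activator; no base is present, so the α-carbon is not enolised and stays (R).

Step 2
Reactants: 2 (2R)-2-methylbutanoyl chloride; 3 phloroglucinol (benzene-1,3,5-triol)
Product: 4 (2R)-2-methyl-1-(2,4,6-trihydroxyphenyl)butan-1-one
Conditions: AlCl3 (3.5 equiv), PhNO2/CH2Cl2, 0 °C → rt, 12 h; ice/1 M HCl
Reagents that add atoms: none
Why: Friedel–Crafts C-acylation of the very electron-rich triol stops at mono-acylation because the ketone deactivates the ring, and at ≤25 °C the activated acyl species is captured faster than it can lose its α-proton, so the (R) centre is retained (ee checked by chiral HPLC).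

Step 3
Reactants: 4 (2R)-2-methyl-1-(2,4,6-trihydroxyphenyl)butan-1-one
Product: 6 3,5-dihydroxy-4,4-dimethyl-2-[(2R)-2-methylbutanoyl]cyclohexa-2,5-dien-1-one, via C-monomethyl ketone 5 (not isolated)
Conditions: NaOMe (3.5 equiv), MeI (2.2 equiv), MeOH, 0 °C → rt, 12 h; 1 M HCl; chromatography
Reagents that add atoms: iodomethane (MeI), CI
Why: Dearomative double C-methylation of the phloroglucinolate polyanion (C-alkylation of an ambident phenolate in a protic solvent): the first methyl gives 5, the second enters the same carbon and breaks aromaticity, and the polyanion is not deprotonated at the side-chain α-carbon, so that centre is kept.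

Step 4
Reactants: 6 3,5-dihydroxy-4,4-dimethyl-2-[(2R)-2-methylbutanoyl]cyclohexa-2,5-dien-1-one; 7 geranyl bromide, (2E)-1-bromo-3,7-dimethylocta-2,6-diene
Product: 8 2-[(2E)-3,7-dimethylocta-2,6-dien-1-yl]-3,5-dihydroxy-4,4-dimethyl-6-[(2R)-2-methylbutanoyl]cyclohexa-2,5-dien-1-one
Conditions: NaOMe (2.0 equiv), MeOH, 0 °C; 7 (1.0 equiv) added over 1 h; → rt, 3 h; 1 M HCl; chromatography
Reagents that add atoms: none
Why: SN2 C-alkylation of the trione dianion at its only free ring CH (the protic medium solvates oxygen and favours C- over O-alkylation); the allylic bromide keeps its (E) geometry and no stereocentre is touched.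

Step 5
Reactants: 8 2-[(2E)-3,7-dimethylocta-2,6-dien-1-yl]-3,5-dihydroxy-4,4-dimethyl-6-[(2R)-2-methylbutanoyl]cyclohexa-2,5-dien-1-one
Product: 9 (2R)-5-hydroxy-2,8,8-trimethyl-6-[(2R)-2-methylbutanoyl]-2-(4-methylpent-3-en-1-yl)-2H-chromen-7(8H)-one (target CNP0313486.1)
Conditions: Pd(OCOCF3)2 (10 mol %), (M,S,S)-iPr-SPRIX (spiro bis(isoxazoline) ligand, 12 mol %), p-benzoquinone (2.0 equiv), CH2Cl2, 0 → 25 °C, N2, dark, 24–48 h; silica chromatography at ≤25 °C
Reagents that add atoms: none
Why: Proposed new method: an enantioselective 6-endo Wacker-type oxidative cyclisation in which a cyclic β-triketone enol (a vinylogous acid, not a phenol) is the O-nucleophile and the product is a non-aromatic 2H-pyran with an O-bearing quaternary centre; the electrophilic bis(isoxazoline)-bound divalent palladium (weakly held trifluoroacetates, no base, so the triketone is not parked as an O,O-chelate) binds the proximal (2E)-alkene on its C3′-Si face, the C3-OH oxygen of 8 (between the CMe2 carbon and the geranyl-bearing carbon; the central oxygen is either tied in the acyl hydrogen-bond chelate or screened by the sec-butyl group) attacks anti at the tertiary carbon C3′ on its Re face (Markovnikov, 6-endo), which sets (2R), and β-hydride elimination toward the doubly activated C1′ methylene gives the conjugated pyran C3=C4 alkene while benzoquinone reoxidises zerovalent palladium; the closest known reaction type is the palladium–chiral bis(isoxazoline) or bis(oxazoline) catalysed Wacker-type cyclisation of ortho-allyl and ortho-geranyl phenols to dihydrobenzofurans and 2H-chromenes.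

**Compound list**
1 | (2R)-2-methylbutanoic acid | CC[C@@H](C)C(=O)O | starting material
2 | (2R)-2-methylbutanoyl chloride | CC[C@@H](C)C(=O)Cl | intermediate
3 | phloroglucinol (benzene-1,3,5-triol) | Oc1cc(O)cc(O)c1 | starting material
4 | (2R)-2-methyl-1-(2,4,6-trihydroxyphenyl)butan-1-one | CC[C@@H](C)C(=O)c1c(O)cc(O)cc1O | intermediate
5 | (2R)-2-methyl-1-(2,4,6-trihydroxy-3-methylphenyl)butan-1-one | CC[C@@H](C)C(=O)c1c(O)cc(O)c(C)c1O | intermediate
6 | 3,5-dihydroxy-4,4-dimethyl-2-[(2R)-2-methylbutanoyl]cyclohexa-2,5-dien-1-one | CC[C@@H](C)C(=O)C1=C(O)C(C)(C)C(O)=CC1=O | intermediate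
7 | geranyl bromide, (2E)-1-bromo-3,7-dimethylocta-2,6-diene | CC(C)=CCC/C(C)=C/CBr | starting material
8 | 2-[(2E)-3,7-dimethylocta-2,6-dien-1-yl]-3,5-dihydroxy-4,4-dimethyl-6-[(2R)-2-methylbutanoyl]cyclohexa-2,5-dien-1-one | CC[C@@H](C)C(=O)C1=C(O)C(C)(C)C(O)=C(C/C=C(\C)CCC=C(C)C)C1=O | intermediate
9 | (2R)-5-hydroxy-2,8,8-trimethyl-6-[(2R)-2-methylbutanoyl]-2-(4-methylpent-3-en-1-yl)-2H-chromen-7(8H)-one | CC[C@@H](C)C(=O)C1=C(O)C2=C(O[C@](C)(CCC=C(C)C)C=C2)C(C)(C)C1=O | target

**Totals**
Total step count: 5. Longest linear sequence: 5 steps (1 → 2 → 4 → 6 → 8 → 9).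

**Three steps most likely to fail**

Step 5 (the proposed new step). The risks are that the triketone sequesters divalent palladium, that closure goes through the central oxygen or in the 5-exo mode, and that facial selectivity is only moderate. A diastereomer ratio below about 95:5 is upgraded by preparative HPLC on a chiral phase; 9 is kept cold and dark because a non-aromatic 2H-pyran can epimerise at C2 by thermal ring opening. The fallback uses known chemistry, sets out from 6 and comes back at 9, bypassing steps 4 and 5. Trione 6 is condensed with commercial citral (E/Z mixture, 1.2 equiv) under ethylenediammonium diacetate catalysis (10 mol %, MeOH, 25–50 °C). Knoevenagel condensation at the free ring CH gives the alkylidene trione F1 (a 1-oxatriene). F1 closes by oxa-6π electrocyclisation through the non-enolisable ketone next to the CMe2 carbon to give 9 together with the (2S)-epimer of 9 F2 in about a 1:1 ratio. The two diastereomers are separated by preparative HPLC on an amylose carbamate chiral phase, and F2 is recycled by warming in toluene, which re-opens it to F1 and re-closes it to the 1:1 mixture.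

Step 3. Limiting MeI gives the gem-dimethyl trione only in moderate yield (about 40% expected) beside 3,5-dimethyl, trimethyl and tetramethyl products. The fallback sets out from 4 and comes back at 8, replacing steps 3 and 4 by the inverted order. Ketone 4 is first C-geranylated with 7 (NaOMe, MeOH, 0 °C) to give the aromatic 3-geranyl ketone F3. Dearomative methylation (NaOMe, MeI, MeOH, 0 °C → rt) then passes through the 5-methyl ketone F4, and the second methyl on the same carbon gives 8 directly. The methylation now has only one free ring CH, so the over-methylated products of step 3 cannot form; the minor isomer methylated at the geranyl-bearing carbon is removed by chromatography.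

Step 4. The risks are O-geranylation, double alkylation at the same carbon and methanolysis of the bromide. The fallback sets out from 6 and comes back at 8 by a Tsuji–Trost allylation: 6, commercial geranyl acetate (1.05 equiv), Pd(PPh3)4 (5 mol %), Et3N (1.2 equiv), THF, 25 °C. The soft trione carbon attacks the unhindered terminus of the π-geranyl complex formed by zerovalent palladium, and any O-geranyl product re-ionises under the same catalyst and drains to the linear (E) C-alkylated product 8. This fallback makes no compound outside the list (F0).

**Further compounds**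
F1 | step 5 | 2-(3,7-dimethylocta-2,6-dien-1-ylidene)-5-hydroxy-6,6-dimethyl-4-[(2R)-2-methylbutanoyl]cyclohex-4-ene-1,3-dione (alkylidene trione, alkene isomers not defined) | CC[C@@H](C)C(=O)C1=C(O)C(C)(C)C(=O)C(=CC=C(C)CCC=C(C)C)C1=O
F2 | step 5 | (2S)-5-hydroxy-2,8,8-trimethyl-6-[(2R)-2-methylbutanoyl]-2-(4-methylpent-3-en-1-yl)-2H-chromen-7(8H)-one ((2S)-epimer of 9) | CC[C@@H](C)C(=O)C1=C(O)C2=C(O[C@@](C)(CCC=C(C)C)C=C2)C(C)(C)C1=O
F3 | step 3 | (2R)-1-{3-[(2E)-3,7-dimethylocta-2,6-dien-1-yl]-2,4,6-trihydroxyphenyl}-2-methylbutan-1-one (3-geranyl ketone) | CC[C@@H](C)C(=O)c1c(O)cc(O)c(C/C=C(\C)CCC=C(C)C)c1O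
F4 | step 3 | (2R)-1-{3-[(2E)-3,7-dimethylocta-2,6-dien-1-yl]-2,4,6-trihydroxy-5-methylphenyl}-2-methylbutan-1-one (5-methyl ketone) | CC[C@@H](C)C(=O)c1c(O)c(C)c(O)c(C/C=C(\C)CCC=C(C)C)c1O
F0 | step 4 | none | none
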